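**Retrosynthetic overview**
- Target ⇒ cleave the 13-O–Si bond and the C6–OAc bond: O–H insertion of acetic acid into an α′-diazo enone, with C6 set by α-face ketonisation of the resulting acetoxy dienol.
- α′-Diazo enone ⇒ C6=N2 disconnection: diazo transfer to the 13-O-silyl 7-oxo-8-ene.
- Enone ⇒ C7–O disconnection: allylic hydroxylation of the exocyclic 8(17)-alkene, oxidation, then exo-to-endo shift of the double bond.
- Exocyclic alkene ⇒ sclareol, by selective O-silylation of the side-chain carbinol and dehydration of the ring carbinol.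
- No ring is formed: rings A and B, C5, C10 and C13 come unchanged from sclareol; ring B is only refunctionalised (C8, then C7, then C6).

Assumption: labdane numbering; α is the face of H-5 and β the face of the C10 methyl, so the target is (13R)-6β-acetoxy-13-hydroxylabda-8,14-dien-7-one (6S), in the same absolute series as natural (−)-sclareol.

**Step 1**
Reactants: 1 (−)-sclareol
Product: 3 (13R)-13-(triethylsilyloxy)labda-8(17),14-diene, via 13-O-triethylsilylsclareol 2 (not isolated)
Conditions: TESOTf (1.05 equiv), 2,6-lutidine, CH2Cl2, −78 °C; then pyridine, SOCl2, −78 to −40 °C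
Reagents that add atoms: triethylsilyl trifluoromethanesulfonate, CC[Si](CC)(CC)OS(=O)(=O)C(F)(F)F
Why: The side-chain carbinol is the less hindered of the two tertiary alcohols and is silylated first (silyl ether formation), and the chlorosulfite of the equatorial 8α-oxygen then has only methyl hydrogens antiperiplanar, so pyridine-induced E2 dehydration gives mainly the exocyclic 8(17)-alkene without a free C8 cation (minor ring-alkene isomers are removed on AgNO3-silica); no stereocentre is created and C5, C9, C10 and C13 are untouched.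

**Step 2**
Reactants: 3 (13R)-13-(triethylsilyloxy)labda-8(17),14-diene
Product: 4 (13R)-13-(triethylsilyloxy)labda-8(17),14-dien-7α-ol
Conditions: SeO2 (0.5 equiv), t-BuOOH (3 equiv), CH2Cl2, 0 °C to rt
Reagents that add atoms: tert-butyl hydroperoxide, CC(C)(C)OO (terminal oxidant; its oxygen is delivered through selenium dioxide, O=[Se]=O)
Why: Selenium dioxide allylic hydroxylation (Riley oxidation: ene reaction, then [2,3]-sigmatropic shift) attacks the only alkene that has allylic hydrogens, prefers the ring CH2 (C7) over the C9 methine and delivers oxygen to C7 from the open α face, a stereocentre that is erased in step 3; the vinyl group and the silyl ether are inert.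

**Step 3**
Reactants: 4 (13R)-13-(triethylsilyloxy)labda-8(17),14-dien-7α-ol
Product: 6 (13R)-13-(triethylsilyloxy)labda-8,14-dien-7-one, via exocyclic enone 5 (not isolated)
Conditions: MnO2, CH2Cl2, rt; filter through Celite, swap solvent; then RhCl3·3H2O (5 mol%), K2CO3 (10 mol%), EtOH, 70 °C
Reagents that add atoms: none
Why: MnO2 oxidises only the secondary allylic alcohol, and a rhodium hydride formed from RhCl3 in ethanol then moves the exocyclic double bond into the ring to the more stable tetrasubstituted conjugated enone (hydrometalation/β-hydride elimination alkene isomerisation, thermodynamic control); this removes the C7 and C9 stereocentres and creates none, and the vinyl group cannot migrate because C13 bears no hydrogen.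

**Step 4**
Reactants: 6 (13R)-13-(triethylsilyloxy)labda-8,14-dien-7-one
Product: 8 (13R)-6-diazo-13-(triethylsilyloxy)labda-8,14-dien-7-one, via trifluoroacetyl ketone 7 (not isolated)
Conditions: LiN(SiMe3)2, THF, −78 °C; CF3CO2CH2CF3, −78 °C; then MsN3, Et3N, H2O, MeCN, rt
Reagents that add atoms: methanesulfonyl azide, CS(=O)(=O)N=[N+]=[N-]; 2,2,2-trifluoroethyl trifluoroacetate, O=C(OCC(F)(F)F)C(F)(F)F (its acyl group stays only in 7)
Why: Danheiser detrifluoroacetylative diazo transfer (Regitz type): kinetic α′-deprotonation at C6 gives the cross-conjugated dienolate, C-trifluoroacetylation activates C6, and sulfonyl azide addition with loss of N-mesyl trifluoroacetamide forms the C6=N2 bond; no stereocentre is involved and the silyl ether avoids a second deprotonation.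

**Step 5**
Reactants: 8 (13R)-6-diazo-13-(triethylsilyloxy)labda-8,14-dien-7-one
Product: 11 (13R)-6β-acetoxy-13-hydroxylabda-8,14-dien-7-one (target), via acetoxy dienol 9 (not isolated), via O-silylated target 10 (not isolated)
Conditions: Rh2(O2CCPh3)4 (1 mol%), AcOH (10 equiv), (PhO)2P(O)OH (2 mol%), CH2Cl2, −20 °C, slow addition of 8; then HF·pyridine, pyridine, THF, 0 °C to rt
Reagents that add atoms: acetic acid, CC(=O)O
Why: Proposed new method: dirhodium-carbene O–H insertion of acetic acid into a ring-fused α′-diazo enone, with the new stereocentre set by substrate-controlled ketonisation: loss of N2 gives the carbene at C6, acetic acid (in excess, with bulky triphenylacetate ligands to slow the competing 1,2-hydride shift from C5) bonds through oxygen to the carbene carbon and the metal departs to leave planar 6-acetoxy dienol 9, and the acetic acid/diphenyl phosphate proton shuttle then protonates C6 from the open α face (the β face is blocked by the syn-axial C4 and C10 methyls), which forces the acetate into the hindered axial 6β position (6S) that an external acetoxylating reagent would not reach; the closest known reaction type is dirhodium-catalysed O–H insertion of carboxylic acids into α-diazo ketones, including enantioselective variants with chiral proton shuttles, not shown for α′-diazo enones or for setting an axial ring stereocentre under substrate control, and HF·pyridine finally cleaves the silyl ether without epimerising the α-acetoxy ketone.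

**Compound list**
1 | (−)-sclareol, (13R)-labd-14-ene-8α,13-diol | C=C[C@](C)(O)CC[C@H]1[C@](C)(O)CC[C@H]2C(C)(C)CCC[C@]12C | starting material
2 | 13-O-triethylsilylsclareol | C=C[C@](C)(O[Si](CC)(CC)CC)CC[C@H]1[C@](C)(O)CC[C@H]2C(C)(C)CCC[C@]12C | intermediate
3 | (13R)-13-(triethylsilyloxy)labda-8(17),14-diene (13-O-triethylsilylmanool) | C=C[C@](C)(O[Si](CC)(CC)CC)CC[C@H]1C(=C)CC[C@H]2C(C)(C)CCC[C@]12C | intermediate
4 | (13R)-13-(triethylsilyloxy)labda-8(17),14-dien-7α-ol | C=C[C@](C)(O[Si](CC)(CC)CC)CC[C@H]1C(=C)[C@H](O)C[C@H]2C(C)(C)CCC[C@]12C | intermediate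
5 | (13R)-13-(triethylsilyloxy)labda-8(17),14-dien-7-one | C=C[C@](C)(O[Si](CC)(CC)CC)CC[C@H]1C(=C)C(=O)C[C@H]2C(C)(C)CCC[C@]12C | intermediate
6 | (13R)-13-(triethylsilyloxy)labda-8,14-dien-7-one | C=C[C@](C)(O[Si](CC)(CC)CC)CCC1=C(C)C(=O)C[C@H]2C(C)(C)CCC[C@]12C | intermediate
7 | 6-trifluoroacetyl derivative of 6, drawn as its ring enol | C=C[C@](C)(O[Si](CC)(CC)CC)CCC1=C(C)C(O)=C(C(=O)C(F)(F)F)[C@H]2C(C)(C)CCC[C@]12C | intermediate
8 | (13R)-6-diazo-13-(triethylsilyloxy)labda-8,14-dien-7-one | C=C[C@](C)(O[Si](CC)(CC)CC)CCC1=C(C)C(=O)C(=[N+]=[N-])[C@H]2C(C)(C)CCC[C@]12C | intermediate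
9 | (13R)-6-acetoxy-13-(triethylsilyloxy)labda-6,8,14-trien-7-ol | C=C[C@](C)(O[Si](CC)(CC)CC)CCC1=C(C)C(O)=C(OC(C)=O)[C@H]2C(C)(C)CCC[C@]12C | intermediate
10 | (13R)-6β-acetoxy-13-(triethylsilyloxy)labda-8,14-dien-7-one | C=C[C@](C)(O[Si](CC)(CC)CC)CCC1=C(C)C(=O)[C@@H](OC(C)=O)[C@H]2C(C)(C)CCC[C@]12C | intermediate
11 | (13R)-6β-acetoxy-13-hydroxylabda-8,14-dien-7-one | C=C[C@](C)(O)CCC1=C(C)C(=O)[C@@H](OC(C)=O)[C@H]2C(C)(C)CCC[C@]12C | target

**Step count and risks**
Total step count: 5. Longest linear sequence: 5 steps (fully linear from sclareol).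

The three steps most likely to fail are steps 1, 3 and 5.

Step 1 may fail through poor discrimination between the two tertiary alcohols or through a high proportion of ring-alkene isomers. The fallback sets out from 1 and returns at 3. Both alcohols are acetylated (AcCl, N,N-dimethylaniline) to sclareol 8,13-diacetate F1. The strained ring acetate is removed by thermal syn-elimination (2,4,6-collidine, reflux) to manool 13-acetate F2. Saponification (KOH, MeOH) gives manool F3, which is silylated (TESOTf, 2,6-lutidine) to 3.

Step 3 may fail if the rhodium hydride does not move the hindered double bond cleanly, or reduces the enone or attacks the silyl ether. The fallback sets out from crude 5 and returns at 6. Conjugate reduction with LiBH(sec-Bu)3 and trapping with Me3SiCl gives (13R)-13-(triethylsilyloxy)-7-(trimethylsilyloxy)labda-7,14-diene F4. Saegusa–Ito oxidation (Pd(OAc)2, MeCN) then places the double bond at the 8(9) position by β-hydride elimination of H-9.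

Step 5, the proposed new step, may fail through 1,2-hydride shift of the carbene to the 5,8-dien-7-one, or through a protonation path that gives the 6α epimer. The fallback uses only known chemistry, sets out from 6 and returns at 11. α′-Acetoxylation with Mn(OAc)3·2H2O (benzene, reflux) gives (13R)-6α-acetoxy-13-(triethylsilyloxy)labda-8,14-dien-7-one F5 (mainly this epimer). Soft enolisation (Me3SiOTf, Et3N) gives (13R)-6-acetoxy-13-(triethylsilyloxy)-7-(trimethylsilyloxy)labda-6,8,14-triene F6. HF·pyridine then removes both silyl groups and protonates C6 kinetically from the α face to give 11.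

**Further compounds**
F1 | step 1 | sclareol 8,13-diacetate | C=C[C@](C)(OC(C)=O)CC[C@H]1[C@](C)(OC(C)=O)CC[C@H]2C(C)(C)CCC[C@]12C
F2 | step 1 | manool 13-acetate | C=C[C@](C)(OC(C)=O)CC[C@H]1C(=C)CC[C@H]2C(C)(C)CCC[C@]12C
F3 | step 1 | manool, (13R)-labda-8(17),14-dien-13-ol | C=C[C@](C)(O)CC[C@H]1C(=C)CC[C@H]2C(C)(C)CCC[C@]12C
F4 | step 3 | (13R)-13-(triethylsilyloxy)-7-(trimethylsilyloxy)labda-7,14-diene | C=C[C@](C)(O[Si](CC)(CC)CC)CC[C@H]1C(C)=C(O[Si](C)(C)C)C[C@H]2C(C)(C)CCC[C@]12C
F5 | step 5 | (13R)-6α-acetoxy-13-(triethylsilyloxy)labda-8,14-dien-7-one | C=C[C@](C)(O[Si](CC)(CC)CC)CCC1=C(C)C(=O)[C@H](OC(C)=O)[C@H]2C(C)(C)CCC[C@]12C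
F6 | step 5 | (13R)-6-acetoxy-13-(triethylsilyloxy)-7-(trimethylsilyloxy)labda-6,8,14-triene | C=C[C@](C)(O[Si](CC)(CC)CC)CCC1=C(C)C(O[Si](C)(C)C)=C(OC(C)=O)[C@H]2C(C)(C)CCC[C@]12C
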